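**Retrosynthetic overview**

1. Target ⇐ selective O-acylation of a cyclic diol with nonadecanoic acid ⇐ ring-closing metathesis (Z C5=C6; the nine-membered carbocycle is formed last) of an oxolane triene-diol.
2. Oxolane diol ⇐ hydride opening of a temporary seven-membered lactone and deoxygenation of a γ-lactone in a cis-fused bis-lactone, whose C3 pentadienyl arm comes from Pd α-alkenylation with 2-bromopenta-1,4-diene.
3. Key disconnection C3a–C8a: bis-lactone ⇐ intramolecular carbene-catalysed homoenolate annulation, the enal β-carbon adding to the ketone of a dienyl α-keto ester tethered through the tertiary alcohol; the quaternary ether carbon is set here.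
4. Enal keto ester ⇐ (S)-linalool (ozonolysis/Wittig; carbinol stereocentre from the chiral pool) + a dienyl keto acid (pyruvic acid + prenal).
5. Ring order: γ-lactone (future oxolane) and tether lactone together, then the oxolane by lactone deoxygenation, tether cut, nine-membered ring last.

Assumption 1: (S)-(+)-linalool is bought in high enantiomeric purity and supplies the tertiary carbinol centre unchanged.
Assumption 2: the (5aR,10bS) enantiomer of the triazolium precatalyst is taken to give the required (3aS) centre; if the sense is opposite, the commercial antipode is used under the same conditions.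

**Step 1**
Reactants: 1 2,3-dibromopropene; 2 vinylmagnesium bromide
Product: 3 2-bromopenta-1,4-diene
Conditions: CuI (5 mol %), THF, −20 °C → rt
Reagents that add atoms: vinylmagnesium bromide 2, C=C[Mg]Br
Why: Copper-catalysed allyl–vinyl Grignard cross-coupling displaces only the allylic bromide (direct and allyl-transposed attack give the same product), the vinylic C–Br being inert, which leaves the 1,1-disubstituted vinyl bromide needed in step 6.

**Step 2**
Reactants: 4 pyruvic acid; 5 3-methylbut-2-enal
Product: 6 (3E)-6-methyl-2-oxohepta-3,5-dienoic acid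
Conditions: KOH, MeOH/H2O, 0 °C → rt; then HCl (aq)
Reagents that add atoms: 3-methylbut-2-enal 5, CC(C)=CC=O
Why: Crossed aldol (Claisen–Schmidt) condensation of the pyruvate enolate with an aldehyde that has no sp3 α-hydrogen, followed by E1cB dehydration to the conjugated (3E) keto acid.

**Step 3**
Reactants: 7 (S)-linalool [(3S)-3,7-dimethylocta-1,6-dien-3-ol]; 8 (triphenylphosphoranylidene)acetaldehyde
Product: 10 (2E,6S)-6-hydroxy-6-methylocta-2,7-dienal, via vinyl lactol 9 (not isolated)
Conditions: O3, CH2Cl2, −78 °C (Sudan Red 7B end point); PPh3, −78 °C → rt; then 8, toluene, 80 °C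
Reagents that add atoms: ozone, [O-][O+]=O (its oxygen is carried in 9 only); (triphenylphosphoranylidene)acetaldehyde 8, O=CC=P(c1ccccc1)(c1ccccc1)c1ccccc1
Why: Ozone cleaves the electron-rich trisubstituted alkene much faster than the vinyl group, PPh3 reduces the ozonide to the hydroxy aldehyde resting as lactol 9, and Wittig olefination with the stabilised formyl ylide through the open-chain form gives the (E)-enal, the carbinol stereocentre coming untouched from the chiral pool.

**Step 4**
Reactants: 6 (3E)-6-methyl-2-oxohepta-3,5-dienoic acid; 10 (2E,6S)-6-hydroxy-6-methylocta-2,7-dienal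
Product: 12 (3S,6E)-3-methyl-8-oxoocta-1,6-dien-3-yl (3E)-6-methyl-2-oxohepta-3,5-dienoate, via acid chloride 11 (not isolated)
Conditions: 6, (COCl)2, DMF (cat.), CH2Cl2, 0 °C, then evaporate; 10, pyridine, DMAP (10 mol %), CH2Cl2, −20 °C → rt
Reagents that add atoms: (3E)-6-methyl-2-oxohepta-3,5-dienoic acid 6, CC(C)=C/C=C/C(=O)C(=O)O; oxalyl chloride, O=C(Cl)C(=O)Cl (its chlorine is carried in 11 only)
Why: DMAP-catalysed nucleophilic acyl substitution with a strongly electrophilic α-keto acyl chloride esterifies the hindered tertiary allylic alcohol under basic, non-ionising conditions, so the carbinol centre is retained and the enal is untouched.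

**Step 5 (key step)**
Reactants: 12 (3S,6E)-3-methyl-8-oxoocta-1,6-dien-3-yl (3E)-6-methyl-2-oxohepta-3,5-dienoate
Product: 13 (3aS,6S,8aS)-6-ethenyl-6-methyl-8a-[(1E)-4-methylpenta-1,3-dien-1-yl]hexahydrofuro[2,3-c]oxepine-2,8-dione (cis-fused; locants O1, C2 γ-lactone carbonyl, C3, C3a, C4, C5, C6, O7, C8 seven-membered-lactone carbonyl, C8a)
Conditions: (5aR,10bS)-2-mesityl-5a,10b-dihydro-4H,6H-indeno[2,1-b][1,2,4]triazolo[4,3-d][1,4]oxazin-2-ium chloride (15 mol %), DBU (15 mol %), toluene (0.005 M), 40 °C
Reagents that add atoms: none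
Why: Proposed new method: the carbene adds to the aldehyde and the Breslow intermediate reacts as a homoenolate, so the normally electrophilic enal β-carbon attacks the equally electrophilic keto carbon of the tethered α-keto ester (seven-membered ring, with 1,2-addition favoured over conjugate addition by ring size), after which the tertiary alkoxide acylates on the acyl azolium to close the γ-lactone and release the catalyst; the chiral triazolium fixes the face of the β-carbon (C3a), and because the bulky azolium-enol arm avoids the dienyl group in the cyclic transition state the new ring oxygen lies cis to C3, giving the cis-fused quaternary centre C8a; the closest known reaction is the intermolecular carbene-catalysed homoenolate annulation of enals with α-keto esters to γ-butyrolactones.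

**Step 6**
Reactants: 13 the bis-lactone of step 5; 3 2-bromopenta-1,4-diene
Product: 14 (3R,3aS,6S,8aR)-6-ethenyl-6-methyl-8a-[(1E)-4-methylpenta-1,3-dien-1-yl]-3-(penta-1,4-dien-2-yl)hexahydrofuro[2,3-c]oxepine-2,8-dione
Conditions: LiN(SiMe3)2, THF, −78 °C; ZnCl2; then 3, Pd2(dba)3 (2.5 mol %), P(t-Bu)3 (10 mol %), THF, rt → 50 °C
Reagents that add atoms: 2-bromopenta-1,4-diene 3, C=CCC(Br)=C
Why: Palladium-catalysed α-alkenylation of a zinc lactone enolate (Reformatsky/Negishi-type enolate cross-coupling after oxidative addition of zerovalent palladium into the vinyl bromide) works at C3, the only enolisable position, and C–C bond formation as well as any later equilibration puts the new group on the convex face, trans to the C3a–C4 bond.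

**Step 7**
Reactants: 14 the alkenylated bis-lactone of step 6
Product: 16 (3R,3aS,6S,8aR)-6-ethenyl-6-methyl-8a-[(1E)-4-methylpenta-1,3-dien-1-yl]-3-(penta-1,4-dien-2-yl)hexahydrofuro[2,3-c]oxepin-8-one, via bicyclic lactol 15 (not isolated)
Conditions: i-Bu2AlH (1.1 equiv), CH2Cl2, −78 °C; then Et3SiH (3 equiv), BF3·OEt2 (2 equiv), −78 → −30 °C
Reagents that add atoms: none
Why: i-Bu2AlH reduces the γ-lactone to the lactol while the seven-membered lactone (tertiary-alkyl ester with a quaternary α-carbon, pivalate-like) is too hindered to react, and BF3-promoted ionic hydrogenation of the lactol through its oxocarbenium ion with Et3SiH gives the oxolane without touching a stereocentre, the adjacent lactone carbonyl disfavouring ionisation of the C8a–O bond.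

**Step 8**
Reactants: 16 the oxolane lactone of step 7
Product: 17 (3S)-5-[(2R,3S,4R)-2-(hydroxymethyl)-2-[(1E)-4-methylpenta-1,3-dien-1-yl]-4-(penta-1,4-dien-2-yl)oxolan-3-yl]-3-methylpent-1-en-3-ol
Conditions: LiAlH4, THF, 0 → 40 °C
Reagents that add atoms: none
Why: LiAlH4 reduction of the remaining lactone cuts the tether, releasing the primary hydroxymethyl group on the quaternary ether carbon and the tertiary allylic alcohol, with no stereocentre involved and the alkenes and oxolane inert to hydride.

**Step 9**
Reactants: 17 the seco diol of step 8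
Product: 18 (1S,4S,5Z,9R,12R)-12-(hydroxymethyl)-4-methyl-8-methylidene-12-[(1E)-4-methylpenta-1,3-dien-1-yl]-11-oxabicyclo[7.3.0]dodec-5-en-4-ol (C1 and C9 ring-fusion carbons, C12 quaternary ether carbon)
Conditions: second-generation Hoveyda–Grubbs catalyst (10 mol %), 2,6-dichloro-1,4-benzoquinone (20 mol %), toluene (0.001 M), 80 °C
Reagents that add atoms: none
Why: Ring-closing metathesis in which the ruthenium carbene loads on the unhindered allyl terminus and closes onto the vinyl carbinol at high dilution, ring strain allowing only the Z alkene in the nine-membered ring and the 1,1-disubstituted and dienyl alkenes next to quaternary carbons being much slower partners.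

**Step 10**
Reactants: 18 the cyclic diol of step 9; 19 nonadecanoic acid
Product: 20 [(1S,4S,5Z,9R,12R)-4-hydroxy-4-methyl-8-methylidene-12-[(1E)-4-methylpenta-1,3-dien-1-yl]-11-oxabicyclo[7.3.0]dodec-5-en-12-yl]methyl nonadecanoate (CNP0120482.1)
Conditions: 19, N,N′-dicyclohexylcarbodiimide, DMAP (cat.), CH2Cl2, 0 °C → rt
Reagents that add atoms: nonadecanoic acid 19, CCCCCCCCCCCCCCCCCCC(=O)O
Why: Steglich (carbodiimide/DMAP) esterification acylates only the primary alcohol, the tertiary allylic alcohol being too hindered, and no stereocentre is touched.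

**Compound list**

1 | 2,3-dibromopropene | C=C(Br)CBr | starting material
2 | vinylmagnesium bromide | C=C[Mg]Br | starting material
3 | 2-bromopenta-1,4-diene | C=CCC(Br)=C | intermediate
4 | pyruvic acid | CC(=O)C(=O)O | starting material
5 | 3-methylbut-2-enal | CC(C)=CC=O | starting material
6 | (3E)-6-methyl-2-oxohepta-3,5-dienoic acid | CC(C)=C/C=C/C(=O)C(=O)O | intermediate
7 | (S)-linalool, (3S)-3,7-dimethylocta-1,6-dien-3-ol | C=C[C@@](C)(O)CCC=C(C)C | starting material
8 | (triphenylphosphoranylidene)acetaldehyde | O=CC=P(c1ccccc1)(c1ccccc1)c1ccccc1 | starting material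
9 | (5S)-5-ethenyl-5-methyloxolan-2-ol (anomers) | C=C[C@]1(C)CCC(O)O1 | intermediate
10 | (2E,6S)-6-hydroxy-6-methylocta-2,7-dienal | C=C[C@@](C)(O)CC/C=C/C=O | intermediate
11 | (3E)-6-methyl-2-oxohepta-3,5-dienoyl chloride | CC(C)=C/C=C/C(=O)C(=O)Cl | intermediate
12 | (3S,6E)-3-methyl-8-oxoocta-1,6-dien-3-yl (3E)-6-methyl-2-oxohepta-3,5-dienoate | C=C[C@@](C)(OC(=O)C(=O)/C=C/C=C(C)C)CC/C=C/C=O | intermediate
13 | (3aS,6S,8aS)-6-ethenyl-6-methyl-8a-[(1E)-4-methylpenta-1,3-dien-1-yl]hexahydrofuro[2,3-c]oxepine-2,8-dione | C=C[C@]1(C)CC[C@H]2CC(=O)O[C@@]2(/C=C/C=C(C)C)C(=O)O1 | intermediate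
14 | (3R,3aS,6S,8aR)-6-ethenyl-6-methyl-8a-[(1E)-4-methylpenta-1,3-dien-1-yl]-3-(penta-1,4-dien-2-yl)hexahydrofuro[2,3-c]oxepine-2,8-dione | C=C[C@]1(C)CC[C@H]2[C@H](C(=C)CC=C)C(=O)O[C@@]2(/C=C/C=C(C)C)C(=O)O1 | intermediate
15 | (3R,3aS,6S,8aR)-6-ethenyl-2-hydroxy-6-methyl-8a-[(1E)-4-methylpenta-1,3-dien-1-yl]-3-(penta-1,4-dien-2-yl)hexahydrofuro[2,3-c]oxepin-8-one (C2 anomers) | C=C[C@]1(C)CC[C@H]2[C@H](C(=C)CC=C)C(O)O[C@@]2(/C=C/C=C(C)C)C(=O)O1 | intermediate
16 | (3R,3aS,6S,8aR)-6-ethenyl-6-methyl-8a-[(1E)-4-methylpenta-1,3-dien-1-yl]-3-(penta-1,4-dien-2-yl)hexahydrofuro[2,3-c]oxepin-8-one | C=C[C@]1(C)CC[C@H]2[C@H](C(=C)CC=C)CO[C@@]2(/C=C/C=C(C)C)C(=O)O1 | intermediate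
17 | (3S)-5-[(2R,3S,4R)-2-(hydroxymethyl)-2-[(1E)-4-methylpenta-1,3-dien-1-yl]-4-(penta-1,4-dien-2-yl)oxolan-3-yl]-3-methylpent-1-en-3-ol | C=C[C@@](C)(O)CC[C@H]1[C@H](C(=C)CC=C)CO[C@@]1(/C=C/C=C(C)C)CO | intermediate
18 | (1S,4S,5Z,9R,12R)-12-(hydroxymethyl)-4-methyl-8-methylidene-12-[(1E)-4-methylpenta-1,3-dien-1-yl]-11-oxabicyclo[7.3.0]dodec-5-en-4-ol | C=C1C/C=C\[C@@](C)(O)CC[C@H]2[C@H]1CO[C@@]2(/C=C/C=C(C)C)CO | intermediate
19 | nonadecanoic acid | CCCCCCCCCCCCCCCCCCC(=O)O | starting material
20 | [(1S,4S,5Z,9R,12R)-4-hydroxy-4-methyl-8-methylidene-12-[(1E)-4-methylpenta-1,3-dien-1-yl]-11-oxabicyclo[7.3.0]dodec-5-en-12-yl]methyl nonadecanoate | C=C1C/C=C\[C@@](C)(O)CC[C@H]2[C@H]1CO[C@@]2(/C=C/C=C(C)C)COC(=O)CCCCCCCCCCCCCCCCCC | target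

**Step count**

Total: 10 steps. Longest linear sequence: 8 steps (steps 3 to 10, from 7).

**Steps most likely to fail, with fallbacks**

Step 5 is the largest risk. The ester tether must reach its less favoured s-cis rotamer to close a seven-membered ring, and homoenolate additions to ketones are established mainly between separate partners. Failure would show as enal dimers, the saturated ester, or the wrong ring fusion. The fallback makes the same C3a–C8a bond from the ketone side by a reductive radical cyclisation. It sets out from 7, which is ozonised as in step 3, and the lactol 9 is olefinated with methyl (triphenylphosphoranylidene)acetate to methyl (2E,6S)-6-hydroxy-6-methylocta-2,7-dienoate F1. Acylation with 11 as in step 4 gives (3S,6E)-8-methoxy-3-methyl-8-oxoocta-1,6-dien-3-yl (3E)-6-methyl-2-oxohepta-3,5-dienoate F2. SmI2 (2.2 equiv) with t-BuOH in THF at −78 °C reduces the keto ester to its ketyl, which cyclises onto the enoate β-carbon; the samarium alkoxide then lactonises onto the methyl ester. This comes back to the route at 13, with the ring fusion under substrate (chelate) control and no catalyst control.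

Step 6 couples a hindered lactone enolate with a 1,1-disubstituted vinyl bromide. It may stall through proton transfer to the more acidic product or through migration of the new double bond into conjugation. The fallback reverses the polarity at C3 and sets out from 13. Bromination through the silyl ketene acetal (LiN(SiMe3)2, Me3SiCl, then N-bromosuccinimide) gives (3aR,6S,8aR)-3-bromo-6-ethenyl-6-methyl-8a-[(1E)-4-methylpenta-1,3-dien-1-yl]hexahydrofuro[2,3-c]oxepine-2,8-dione F3 as C3 epimers. Bromide 3 is converted with Mg and then ZnBr2 into bromo(penta-1,4-dien-2-yl)zinc F4. A nickel-catalysed Negishi coupling (NiCl2(MeOCH2CH2OMe) 10 mol %, 2,6-bis[(4S)-4-isopropyl-2-oxazolin-2-yl]pyridine, THF/N,N-dimethylacetamide, 0 °C) joins them through the C3 radical, which is captured trans to the C3a–C4 bond. This comes back to the route at 14.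

Step 9 must close a nine-membered carbocycle. It may give oligomers, or the carbene may attack the internal alkene of the dienyl group and form a bridged seven-membered by-product. The fallback masks the diene and sets out from 17. Tricarbonyl(benzylideneacetone)iron, Fe(CO)3(PhCH=CHCOMe), in toluene at 50 °C binds only the conjugated diene as a zerovalent iron tricarbonyl unit, giving the tricarbonyl(η4-dienyl)iron complex of 17 F5. The same ruthenium catalyst then closes the ring to the tricarbonyl(η4-dienyl)iron complex of 18 F6. (NH4)2Ce(NO3)6 in acetone at −20 °C removes the metal, and the sequence comes back to the route at 18.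

**Further compounds**

F1 | step 5 | methyl (2E,6S)-6-hydroxy-6-methylocta-2,7-dienoate | C=C[C@@](C)(O)CC/C=C/C(=O)OC
F2 | step 5 | (3S,6E)-8-methoxy-3-methyl-8-oxoocta-1,6-dien-3-yl (3E)-6-methyl-2-oxohepta-3,5-dienoate | C=C[C@@](C)(OC(=O)C(=O)/C=C/C=C(C)C)CC/C=C/C(=O)OC
F3 | step 6 | (3aR,6S,8aR)-3-bromo-6-ethenyl-6-methyl-8a-[(1E)-4-methylpenta-1,3-dien-1-yl]hexahydrofuro[2,3-c]oxepine-2,8-dione (C3 epimers) | C=C[C@]1(C)CC[C@H]2C(Br)C(=O)O[C@@]2(/C=C/C=C(C)C)C(=O)O1
F4 | step 6 | bromo(penta-1,4-dien-2-yl)zinc | C=CCC(=C)[Zn]Br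
F5 | step 9 | tricarbonyl(η4-dienyl)iron complex of 17 (written as ligand and metal fragment) | C=C[C@@](C)(O)CC[C@H]1[C@H](C(=C)CC=C)CO[C@@]1(/C=C/C=C(C)C)CO.[Fe].[C-]#[O+].[C-]#[O+].[C-]#[O+]
F6 | step 9 | tricarbonyl(η4-dienyl)iron complex of 18 (written as ligand and metal fragment) | C=C1C/C=C\[C@@](C)(O)CC[C@H]2[C@H]1CO[C@@]2(/C=C/C=C(C)C)CO.[Fe].[C-]#[O+].[C-]#[O+].[C-]#[O+]
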